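At early times, I assumed, the impurity took free catalyst one to one and was finished, so the run went on with whatever that left.

- ochre: substrate 0.16 M; reagent 1.5 equiv; free catalyst 0.096 mol%; second catalyst 5 mol%; impurity 35 µM; run made earlier
- flask: substrate 0.16 M; reagent 1.00 equiv; free catalyst 0.096 mol%; second catalyst 5 mol%; impurity 35 µM

- ochre (time / h: product / %): 6.00: 4.6; 12.0: 8.0; 15.0: 10.2; 25.0: 19.2; 30.0: 22.2

(readings scatter by 1 percentage point)

1. apparent order in free catalyst when 30% of the substrate are converted (percent change of the rate of making product for one percent more free catalyst charged)
2. apparent order in reagent when 30% of the substrate are converted (percent change of the rate of making product for one percent more reagent charged)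

Both charges held 35 µM of impurity against 154 µM of catalyst, so I folded them into one number: f, the share of the catalyst charge left free once the impurity has been taken up, 0.772. Its use was as a gearing. One percent more catalyst charged, with the impurity held fixed, adds nothing to what is poisoned, so free catalyst rises by 1/f percent, 1.30, and that is the order in free catalyst if the rate follows free catalyst.

I then tested whether f was enough. The ochre run made 8.0% in its first 12.0 h and 12 percentage points in its last 15.0 h, a rate ratio of 1.20. With a scatter of 1 point on each reading, that ratio proves neither a rise nor a fall. So the ochre readings left open whether the rate follows free catalyst, and 1.30 stayed conditional on that. On reagent, f says nothing, and I had no reckoning.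

The forecast gave 1.2 (0.7 to 1.6) for free catalyst and 0.3 (0 to 1) for reagent: “Neither charge has been varied, so both values are guesses”.

The flask reached 30% conversion at 1.41 d and gave 0.0077 in free catalyst and 0.78 in reagent.

    substrate + free catalyst ⇌ free catalyst + open intermediate (K = 0.140, k = 9600 M⁻¹ h⁻¹)
    second catalyst + open intermediate ⇌ catalyst intermediate (K = 0.290 M⁻¹, k = 17.0 M⁻¹ h⁻¹)
    reagent + catalyst intermediate → second catalyst + product (k = 280 M⁻¹ h⁻¹)
    free catalyst + impurity → spent catalyst (k = 2.20 × 10⁵ M⁻¹ h⁻¹)

In the flask, open intermediate stood at 0.139 of substrate at 0.600 d and 0.139 at 6.00 d, against K1 of 0.14: a pre-equilibrium. The free share f of the charge runs that first step forward at 4.37 M d⁻¹ with substrate as charged, against 0.0192 M d⁻¹ of product, a ratio of 227.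

(The earlier runs and the new flask are simulated for substances that don't exist, noise included.)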